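Running out cannot be what stops these runs: substrate ends at 48.7% in west, 48.9% in south-east and 48.7% in north-west, though north-west holds 4.00 times the charge of south-east.

| setting | west | south-east | north-west | zeta | epsilon | beta |
|---|---|---|---|---|---|---|
| substrate | 0.020 M | 0.010 M | 0.040 M | 0.020 M (fed, over 3.0 min) | 0.020 M | 0.020 M |
| coupling partner | 0.050 M | 0.050 M | 0.050 M | 0.0500 M | 0.0500 M (fed, over 3.0 min) | 0.0500 M |
| free catalyst | 0.24 mM | 0.24 mM | 0.24 mM | 0.24 mM | 0.24 mM | 0.24 mM |
| remark | run made earlier | run made earlier | run made earlier | all else is in the flask from the start; the feed brings no volume worth counting | all else is in the flask from the start; the feed brings no volume worth counting | everything together at the start |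
| time |  |  |  | 5.0 min | 5.0 min | 5.0 min |

- west (time / min: product / %, substrate / %): 0.250: 2.6, 72.2; 0.333: 4.4, 67.2; 0.500: 5.1, 60.8; 0.833: 8.0, 53.9; 1.33: 9.6, 49.6; 2.00: 10.4, 49.1; 3.00: 10.3, 48.7
- south-east (time / min: product / %, substrate / %): 0.167: 1.4, 78.8; 0.500: 5.7, 60.5; 0.833: 8.1, 53.6; 1.33: 10.3, 49.5; 2.00: 10.2, 49.2; 2.50: 10.4, 48.6; 3.00: 10.2, 48.9
- north-west (time / min: product / %, substrate / %): 0.417: 4.5, 63.4; 0.833: 7.9, 53.6; 1.33: 9.6, 49.9; 1.50: 9.3, 49.5; 2.00: 9.9, 49.3; 2.50: 10.1, 48.7; 3.00: 10.1, 48.7

(scatter of a reading: 0.3 percentage points)

- the best flask by amount of product, in percent of the substrate charged; "all alike" if 1.5 percentage points covers them all (zeta / epsilon / beta / all alike)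
- amount of product at the end, in percent of the substrate charged, zeta
- amount of product at the end, in percent of the substrate charged, epsilon
- amount of product at the end, in percent of the substrate charged, beta

So read a clock. Substrate falls pseudo-first-order against a fading catalyst, so work in logarithms. Take the dose, 0.719, as the natural logarithm of charged over left substrate at the stop. West has used 0.498 of it by 0.500 min, which gives the catalyst a life of 0.425 min. One power of ten of catalyst goes every 0.978 min, so the feed of 3.0 min spans 3.07 powers.

Now bound zeta. Put its whole charge in at the start and 51.3% is taken; put it in after the clock has run down and none is. Each arrival in zeta meets the dose still unused, and that shrinks with a life shorter than the feed, so the real zeta lies between. Counting each arrival's remaining dose as its taken fraction gives the top, 10.2%. Scaling the start-charge share by that remaining dose gives the bottom, 7.27%.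

West turns 20.1% of taken substrate into product, so I hold zeta's product under 2.05%. Beta repeats west, near 10.3%. Leave epsilon's product open, since coupling partner stood at 0.050 M in the three runs' recipes.

The forecast names beta, with zeta 0.8%, epsilon 2.2% and beta 10.3%, and says of fed substrate that “most arrives after the catalyst is dead”.

    free catalyst → spent catalyst B (k = 0.0400 /s)
    substrate + free catalyst → free catalyst + intermediate (k = 120 /M/s)
    coupling partner + free catalyst + intermediate ⇌ free catalyst + product (K = 44.0 /M, k = 1500 /M²/s)
    free catalyst → spent catalyst A (k = 2.00 × 10⁻⁵ /s)

Beta gives 10.2%, epsilon 2.36% and zeta 0.837%, so beta makes more than the other two, as forecast. Zeta has taken 8.44% of its substrate by 5.00 min, above the bottom bound and below the top. Carry the dose to a neighbour of zeta charged with 0.960 mM of free catalyst: scaled with that charge it is 2.88, and with the same life the bounds become 13.4% and 40.8%. That neighbour leaves 77.1% of its substrate, so 22.9% is taken, and it holds product at 6.31%.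

The earlier runs and the new flask are calculated for substances that don't exist, noise included.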